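**Retrosynthetic overview**

1. The strategy rests on C10, the methyl-bearing quaternary carbon shared by rings A and B and flanked by C9 and C5. Ring B is therefore carried as a 2-methylphenol (C9–OH, C10–CH3), and ring A is closed onto it by the C1–C10 bond with loss of aromaticity.
2. Side chain: C12–C13 by B-alkyl Suzuki coupling with 4-bromofuran-2(5H)-one; C9–C11 by vinylation of a C9 enol triflate, which also fixes C8=C9 and the C7 methylene.
3. C5–H (β) and C6–OH (α) come from C5=C6 of the dienone: α-epoxidation, 1,2-hydride shift to the cis-fused 6-ketone, hydride reduction.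
4. Precursor: aryllithium plus acetone, then allylation (C4 to C1); ortho-formylation (C17); bromine on C6 as a para block; hydrolytic kinetic resolution for the (S)-epoxide.
5. Ring order: ring B (bought as arene), ring A (step 9), butenolide ring attached preformed (step 18).

Key step: step 9

**Remarks.** Labdane locants are used: ring A = C1–C5, C10; ring B = C5–C10; chain C11, C12; butenolide C13–C16; C17 = hydroxymethyl carbon. β means the face of the C10 methyl, α the opposite face. The target is (2S,5R,6S,10S): 2α-OH, 6α-OH, 5β-H, cis ring fusion.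
Assumption on the chemistry: in a phenol with hydrogen on C6, the para carbon C6 could close the same six-membered ring as C10 and then rearomatise. C6 therefore carries bromine through the key step, and the bromine is removed directly afterwards.
4-Bromofuran-2(5H)-one is taken as a commercial building block.

**Step 1**
Reactants: 1 3-bromo-2-methylphenol; 2 acetone
Product: 4 3-(2-hydroxypropan-2-yl)-2-methylphenol, via lithium 3-lithio-2-methylphenoxide 3 (not isolated)
Conditions: n-BuLi (1.05 equiv), THF, −78 °C; t-BuLi (2.1 equiv), −78 °C; acetone (3 equiv), −78 → 0 °C; H2O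
Reagents that add atoms: acetone 2, CC(C)=O
Why: Deprotonation of the phenol and bromine–lithium exchange give an aryllithium at the future C5 that undergoes 1,2-addition to acetone, which installs both C4 methyl groups without a phenol protecting group.

**Step 2**
Reactants: 4 3-(2-hydroxypropan-2-yl)-2-methylphenol; 5 allyltrimethylsilane
Product: 6 2-methyl-3-(2-methylpent-4-en-2-yl)phenol
Conditions: allylSiMe3 (3 equiv), Bi(OTf)3 (2 mol %), CH2Cl2, 0 °C → rt; 1 M HCl work-up
Reagents that add atoms: allyltrimethylsilane 5, C=CC[Si](C)(C)C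
Why: The tertiary benzylic alcohol ionises under Lewis acid catalysis and the cation is captured by the allylsilane (Hosomi–Sakurai-type allylation of an alcohol), which creates quaternary C4 with C3, C2 and C1 attached; the allylsilane is far more nucleophilic than the phenol ring, so Friedel–Crafts self-alkylation should stay minor.

**Step 3**
Reactants: 6 2-methyl-3-(2-methylpent-4-en-2-yl)phenol; 7 paraformaldehyde
Product: 8 2-hydroxy-3-methyl-4-(2-methylpent-4-en-2-yl)benzaldehyde
Conditions: (CH2O)n (6 equiv), MgCl2 (1.5 equiv), Et3N (3.8 equiv), MeCN, reflux; 1 M HCl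
Reagents that add atoms: paraformaldehyde 7, C=O
Why: The magnesium-phenoxide-mediated ortho-formylation (Casnati–Skattebøl) delivers formaldehyde through a chelate only to the free ortho carbon (future C8), and a second formaldehyde oxidises the benzylic alkoxide, so the para carbon (future C6) stays untouched.

**Step 4**
Reactants: 8 2-hydroxy-3-methyl-4-(2-methylpent-4-en-2-yl)benzaldehyde
Product: 9 6-(hydroxymethyl)-2-methyl-3-(2-methylpent-4-en-2-yl)phenol
Conditions: NaBH4 (1.0 equiv), MeOH, 0 °C
Reagents that add atoms: none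
Why: Borohydride reduction of the aldehyde gives the C17 alcohol and leaves the terminal alkene alone.

**Step 5**
Reactants: 9 6-(hydroxymethyl)-2-methyl-3-(2-methylpent-4-en-2-yl)phenol
Product: 10 6-{[tert-butyl(dimethyl)silyl]oxymethyl}-2-methyl-3-(2-methylpent-4-en-2-yl)phenol
Conditions: TBSCl (1.1 equiv), imidazole (2.2 equiv), CH2Cl2, 0 °C
Reagents that add atoms: tert-butyldimethylsilyl chloride, CC(C)(C)[Si](C)(C)Cl
Why: Silyl ether formation should occur selectively at the primary benzylic hydroxyl, because the phenol is flanked by two ortho substituents and is much less nucleophilic under these conditions.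

**Step 6**
Reactants: 10 6-{[tert-butyl(dimethyl)silyl]oxymethyl}-2-methyl-3-(2-methylpent-4-en-2-yl)phenol
Product: 11 4-bromo-6-{[tert-butyl(dimethyl)silyl]oxymethyl}-2-methyl-3-(2-methylpent-4-en-2-yl)phenol
Conditions: NBS (1.05 equiv), MeCN, −20 → 0 °C, dark
Reagents that add atoms: N-bromosuccinimide, O=C1CCC(=O)N1Br
Why: Electrophilic aromatic bromination of the phenol can only go para (future C6) because both ortho carbons are substituted, and the phenol ring reacts far faster with NBS than the isolated terminal alkene.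

**Step 7**
Reactants: 11 4-bromo-6-{[tert-butyl(dimethyl)silyl]oxymethyl}-2-methyl-3-(2-methylpent-4-en-2-yl)phenol
Product: 12 racemic 4-bromo-6-{[tert-butyl(dimethyl)silyl]oxymethyl}-2-methyl-3-[2-methyl-1-(oxiran-2-yl)propan-2-yl]phenol
Conditions: mCPBA (1.5 equiv), NaHCO3, CH2Cl2, 0 °C → rt
Reagents that add atoms: 3-chloroperoxybenzoic acid, OOC(=O)c1cccc(Cl)c1
Why: Prilezhaev epoxidation of the monosubstituted alkene; the hindered, para-blocked bromophenol should tolerate the buffered peracid.

**Step 8**
Reactants: 12 racemic 4-bromo-6-{[tert-butyl(dimethyl)silyl]oxymethyl}-2-methyl-3-[2-methyl-1-(oxiran-2-yl)propan-2-yl]phenol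
Product: 13 4-bromo-6-{[tert-butyl(dimethyl)silyl]oxymethyl}-2-methyl-3-{2-methyl-1-[(2S)-oxiran-2-yl]propan-2-yl}phenol
Conditions: (S,S)-(salen)Co(OAc) (1 mol %; salen = N,N′-bis(3,5-di-tert-butylsalicylidene)cyclohexane-1,2-diamine dianion), H2O (0.55 equiv), THF, 0 °C → rt; chromatography
Reagents that add atoms: none
Why: Jacobsen hydrolytic kinetic resolution with the trivalent cobalt salen catalyst enantiomer that hydrolyses the (R)-epoxide (taken to be the (S,S)-complex) should leave the (S)-epoxide in high enantiomeric purity, so the C2 stereocentre is set by catalyst control.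

**Step 9**
Reactants: 13 4-bromo-6-{[tert-butyl(dimethyl)silyl]oxymethyl}-2-methyl-3-{2-methyl-1-[(2S)-oxiran-2-yl]propan-2-yl}phenol
Product: 15 (7S,8aS)-4-bromo-2-{[tert-butyl(dimethyl)silyl]oxymethyl}-7-hydroxy-5,5,8a-trimethyl-6,7,8,8a-tetrahydronaphthalen-1(5H)-one (labdane locants: C9 ketone, C7=C8, C5=C6, 6-Br, 2α-OH), via potassium phenoxide 14 (not isolated)
Conditions: KOt-Bu (1.2 equiv), t-BuOH (0.01 M), 25 → 65 °C, argon, dark; AcOH
Reagents that add atoms: none
Why: The potassium phenoxide reacts through its ortho carbon C10, which opens the epoxide at the terminal carbon C1 by backside attack, so C1–C10 forms, aromaticity is lost and a 6,6-disubstituted cyclohexa-2,4-dienone with the C2 alkoxide results; the closest known reaction type is the base-mediated intramolecular alkylative dearomatisation of ortho-substituted phenols, here with an epoxide in place of the usual halide or sulfonate. Ring A closes in a six-membered mode that is endo for the epoxide (both epoxide carbons enter the ring) and enolendo-exo-tet for the phenoxide, whereas attack at C2 would need a five-membered ring that contains the C10–C5 π bond and a hindered secondary carbon. C10 is set by relay from C2: backside attack places the C2–O bond anti to the forming bond, hence equatorial in a chair, and C9 stays equatorial because it remains in the plane of ring B, so the C10 methyl becomes axial and trans to the C2 oxygen, which is the (2S,10S) arrangement. Carbon over oxygen attack is secured by ring size (six-membered carbocycle against an eight-membered ether), and ortho over para attack by the bromine on C6. High dilution in t-BuOH, which hydrogen-bonds to the phenoxide oxygen and to the epoxide, should suppress intermolecular etherification, and the temperature is kept moderate to spare the benzylic silyl ether.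

**Step 10**
Reactants: 15 (7S,8aS)-4-bromo-2-{[tert-butyl(dimethyl)silyl]oxymethyl}-7-hydroxy-5,5,8a-trimethyl-6,7,8,8a-tetrahydronaphthalen-1(5H)-one
Product: 16 (7S,8aS)-2-{[tert-butyl(dimethyl)silyl]oxymethyl}-7-hydroxy-5,5,8a-trimethyl-6,7,8,8a-tetrahydronaphthalen-1(5H)-one
Conditions: Pd(OAc)2 (5 mol %), PPh3 (10 mol %), HCO2H (2 equiv), Et3N (3 equiv), DMF, 60 °C
Reagents that add atoms: none
Why: Palladium-catalysed formate hydrogenolysis of the vinyl bromide (oxidative addition to zerovalent palladium, decarboxylation of the formate, reductive elimination) should remove the blocking group without touching the dienone.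

**Step 11**
Reactants: 16 (7S,8aS)-2-{[tert-butyl(dimethyl)silyl]oxymethyl}-7-hydroxy-5,5,8a-trimethyl-6,7,8,8a-tetrahydronaphthalen-1(5H)-one
Product: 17 the C2 tert-butyldimethylsilyl ether of 16 (2α,17-bis-silyloxy dienone)
Conditions: TBSCl (1.5 equiv), imidazole (3 equiv), DMF, rt
Reagents that add atoms: tert-butyldimethylsilyl chloride, CC(C)(C)[Si](C)(C)Cl
Why: Standard silylation of the unhindered equatorial C2 alcohol, needed so that this oxygen cannot capture the C5 cation of step 13.

**Step 12**
Reactants: 17 2α,17-bis-silyloxy dienone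
Product: 18 5α,6α-epoxide of 17 (C9 ketone and C7=C8 retained)
Conditions: mCPBA (1.2 equiv), NaHCO3, CH2Cl2, 0 °C
Reagents that add atoms: 3-chloroperoxybenzoic acid, OOC(=O)c1cccc(Cl)c1
Why: Peracid epoxidation takes the electron-richer γ,δ-alkene C5=C6 of the dienone and not the conjugated C7=C8, and comes from the α face because the β face is covered by the axial methyl groups on C4 and C10.

**Step 13**
Reactants: 18 5α,6α-epoxy enone
Product: 19 cis-fused 5β-H ene-dione (C6 and C9 ketones, C7=C8, 2α- and 17-silyloxy)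
Conditions: BF3·OEt2 (0.3 equiv), benzene, 10 °C, short reaction time; aq. NaHCO3
Reagents that add atoms: none
Why: Meinwald rearrangement: the Lewis acid opens the epoxide at tertiary C5 (a cation at C6 is disfavoured by the electron-poor alkene next to it) and the C6 hydrogen, which lies on the β face, shifts to C5 with inversion there, which gives the 6-ketone with 5β-H; the same course is known for 5α,6α-epoxy steroids that carry a 10β-methyl group.

**Step 14**
Reactants: 19 cis-fused 5β-H ene-dione
Product: 20 6α-hydroxy enone (5β-H, C9 ketone, C7=C8)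
Conditions: NaBH4 (1.0 equiv), CeCl3·7H2O (1.2 equiv), MeOH/THF, −78 °C
Reagents that add atoms: none
Why: Luche 1,2-reduction should take the C6 carbonyl, because C9 is shielded by quaternary C10 and the substituted C8, and hydride should arrive from the convex β face of the cis-fused bicycle to give the 6α-alcohol; the non-basic medium should leave C5 unchanged.

**Step 15**
Reactants: 20 6α-hydroxy enone
Product: 21 2α,6α,17-tris-silyloxy enone
Conditions: TBSOTf (1.3 equiv), 2,6-lutidine (2 equiv), CH2Cl2, −78 °C
Reagents that add atoms: tert-butyldimethylsilyl trifluoromethanesulfonate, CC(C)(C)[Si](C)(C)OS(=O)(=O)C(F)(F)F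
Why: Silyl triflate and a hindered base silylate the hindered allylic C6 alcohol under conditions that do not enolise the ketone.

**Step 16**
Reactants: 21 2α,6α,17-tris-silyloxy enone
Product: 23 C9 enol triflate with C8=C9 and a C7 methylene, via lithium enolate 22 (not isolated)
Conditions: LiBH(s-Bu)3 (1.1 equiv), THF, −78 °C; N-(5-chloropyridin-2-yl)bis(trifluoromethanesulfonyl)imide (1.3 equiv), −78 → 0 °C
Reagents that add atoms: N-(5-chloropyridin-2-yl)bis(trifluoromethanesulfonyl)imide, FC(F)(F)S(=O)(=O)N(c1ccc(Cl)cn1)S(=O)(=O)C(F)(F)F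
Why: Conjugate hydride addition of the bulky borohydride at C7 (the carbonyl is blocked by quaternary C10) gives the regiodefined C8=C9 enolate, which is O-triflated at low temperature before the β-silyloxy group on C17 can be lost.

**Step 17**
Reactants: 23 C9 enol triflate; 24 tributyl(vinyl)stannane
Product: 25 9-vinyl diene (C8=C9 and C11=C12)
Conditions: 24 (1.5 equiv), Pd(PPh3)4 (5 mol %), LiCl (3 equiv), THF, 65 °C
Reagents that add atoms: tributyl(vinyl)stannane 24, C=C[Sn](CCCC)(CCCC)CCCC
Why: Stille coupling of an enol triflate with a vinylstannane is reliable for tetrasubstituted triflates next to a quaternary carbon and forms the C9–C11 bond.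

**Step 18**
Reactants: 25 9-vinyl diene; 26 4-bromofuran-2(5H)-one
Product: 28 2α,6α,17-tris-silyl ether of the target, via alkylborane 27 (not isolated)
Conditions: 9-BBN-H (1.5 equiv), THF, 0 °C → rt; then 26 (1.5 equiv), PdCl2(dppf) (5 mol %), AsPh3 (10 mol %), Cs2CO3 (3 equiv), DMF/H2O, rt
Reagents that add atoms: 4-bromofuran-2(5H)-one 26, BrC1=CC(=O)OC1
Why: Hydroboration with 9-BBN-H takes only the terminal vinyl group (boron to C12; the tetrasubstituted C8=C9 is inert), and the B-alkyl Suzuki–Miyaura coupling with the β-bromo butenolide forms C12–C13 and completes the side chain.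

**Step 19**
Reactants: 28 tris-silyl ether of the target
Product: 29 CNP0293367.1, (2S,5R,6S,10S)-2α,6α,17-trihydroxy-5β-labda-8,13-dien-15,16-olide
Conditions: HF·pyridine, pyridine/THF, 0 °C → rt
Reagents that add atoms: none
Why: Buffered fluoride-mediated desilylation should remove all three silyl ethers without isomerising the butenolide or ionising the allylic C17 alcohol.

**Compound list**

1 | 3-bromo-2-methylphenol | Cc1c(O)cccc1Br | starting material
2 | acetone | CC(C)=O | starting material
3 | lithium 3-lithio-2-methylphenoxide | [Li]Oc1cccc([Li])c1C | intermediate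
4 | 3-(2-hydroxypropan-2-yl)-2-methylphenol | Cc1c(O)cccc1C(C)(C)O | intermediate
5 | allyltrimethylsilane | C=CC[Si](C)(C)C | starting material
6 | 2-methyl-3-(2-methylpent-4-en-2-yl)phenol | Cc1c(O)cccc1C(C)(C)CC=C | intermediate
7 | paraformaldehyde (as formaldehyde) | C=O | starting material
8 | 2-hydroxy-3-methyl-4-(2-methylpent-4-en-2-yl)benzaldehyde | Cc1c(O)c(C=O)ccc1C(C)(C)CC=C | intermediate
9 | 6-(hydroxymethyl)-2-methyl-3-(2-methylpent-4-en-2-yl)phenol | Cc1c(O)c(CO)ccc1C(C)(C)CC=C | intermediate
10 | 6-{[tert-butyl(dimethyl)silyl]oxymethyl}-2-methyl-3-(2-methylpent-4-en-2-yl)phenol | Cc1c(O)c(CO[Si](C)(C)C(C)(C)C)ccc1C(C)(C)CC=C | intermediate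
11 | 4-bromo-6-{[tert-butyl(dimethyl)silyl]oxymethyl}-2-methyl-3-(2-methylpent-4-en-2-yl)phenol | Cc1c(O)c(CO[Si](C)(C)C(C)(C)C)cc(Br)c1C(C)(C)CC=C | intermediate
12 | racemic 4-bromo-6-{[tert-butyl(dimethyl)silyl]oxymethyl}-2-methyl-3-[2-methyl-1-(oxiran-2-yl)propan-2-yl]phenol | Cc1c(O)c(CO[Si](C)(C)C(C)(C)C)cc(Br)c1C(C)(C)CC1CO1 | intermediate
13 | (S)-epoxide, key-step precursor | Cc1c(O)c(CO[Si](C)(C)C(C)(C)C)cc(Br)c1C(C)(C)C[C@H]1CO1 | intermediate
14 | potassium phenoxide of 13 | [K+].Cc1c([O-])c(CO[Si](C)(C)C(C)(C)C)cc(Br)c1C(C)(C)C[C@H]1CO1 | intermediate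
15 | (7S,8aS)-4-bromo-2-{[tert-butyl(dimethyl)silyl]oxymethyl}-7-hydroxy-5,5,8a-trimethyl-6,7,8,8a-tetrahydronaphthalen-1(5H)-one | CC1(C)C[C@H](O)C[C@]2(C)C(=O)C(CO[Si](C)(C)C(C)(C)C)=CC(Br)=C12 | intermediate
16 | (7S,8aS)-2-{[tert-butyl(dimethyl)silyl]oxymethyl}-7-hydroxy-5,5,8a-trimethyl-6,7,8,8a-tetrahydronaphthalen-1(5H)-one | CC1(C)C[C@H](O)C[C@]2(C)C(=O)C(CO[Si](C)(C)C(C)(C)C)=CC=C12 | intermediate
17 | 2α,17-bis-silyloxy dienone | CC1(C)C[C@H](O[Si](C)(C)C(C)(C)C)C[C@]2(C)C(=O)C(CO[Si](C)(C)C(C)(C)C)=CC=C12 | intermediate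
18 | 5α,6α-epoxy enone | CC1(C)C[C@H](O[Si](C)(C)C(C)(C)C)C[C@]2(C)C(=O)C(CO[Si](C)(C)C(C)(C)C)=C[C@@H]3O[C@]123 | intermediate
19 | cis-fused 5β-H 7-ene-6,9-dione | CC1(C)C[C@H](O[Si](C)(C)C(C)(C)C)C[C@]2(C)C(=O)C(CO[Si](C)(C)C(C)(C)C)=CC(=O)[C@H]12 | intermediate
20 | 6α-hydroxy enone | CC1(C)C[C@H](O[Si](C)(C)C(C)(C)C)C[C@]2(C)C(=O)C(CO[Si](C)(C)C(C)(C)C)=C[C@H](O)[C@H]12 | intermediate
21 | 2α,6α,17-tris-silyloxy enone | CC1(C)C[C@H](O[Si](C)(C)C(C)(C)C)C[C@]2(C)C(=O)C(CO[Si](C)(C)C(C)(C)C)=C[C@H](O[Si](C)(C)C(C)(C)C)[C@H]12 | intermediate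
22 | lithium C8=C9 enolate | [Li+].CC1(C)C[C@H](O[Si](C)(C)C(C)(C)C)C[C@]2(C)C([O-])=C(CO[Si](C)(C)C(C)(C)C)C[C@H](O[Si](C)(C)C(C)(C)C)[C@H]12 | intermediate
23 | C9 enol triflate | CC1(C)C[C@H](O[Si](C)(C)C(C)(C)C)C[C@]2(C)C(OS(=O)(=O)C(F)(F)F)=C(CO[Si](C)(C)C(C)(C)C)C[C@H](O[Si](C)(C)C(C)(C)C)[C@H]12 | intermediate
24 | tributyl(vinyl)stannane | C=C[Sn](CCCC)(CCCC)CCCC | starting material
25 | 9-vinyl diene | CC1(C)C[C@H](O[Si](C)(C)C(C)(C)C)C[C@]2(C)C(C=C)=C(CO[Si](C)(C)C(C)(C)C)C[C@H](O[Si](C)(C)C(C)(C)C)[C@H]12 | intermediate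
26 | 4-bromofuran-2(5H)-one | BrC1=CC(=O)OC1 | starting material
27 | C12 B-alkyl-9-borabicyclo[3.3.1]nonane | CC1(C)C[C@H](O[Si](C)(C)C(C)(C)C)C[C@]2(C)C(CCB3C4CCCC3CCC4)=C(CO[Si](C)(C)C(C)(C)C)C[C@H](O[Si](C)(C)C(C)(C)C)[C@H]12 | intermediate
28 | 2α,6α,17-tris-silyl ether of the target | CC1(C)C[C@H](O[Si](C)(C)C(C)(C)C)C[C@]2(C)C(CCC3=CC(=O)OC3)=C(CO[Si](C)(C)C(C)(C)C)C[C@H](O[Si](C)(C)C(C)(C)C)[C@H]12 | intermediate
29 | CNP0293367.1, (2S,5R,6S,10S)-2α,6α,17-trihydroxy-5β-labda-8,13-dien-15,16-olide | CC1(C)C[C@H](O)C[C@]2(C)C(CCC3=CC(=O)OC3)=C(CO)C[C@H](O)[C@H]12 | target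

**Step count and risks**

Total: 19 steps. Longest linear sequence: 19 steps (from 1; compounds 2, 5, 7, 24 and 26 are bought).

Step 9. The bromophenoxide may open the epoxide too slowly or at its internal carbon, so that intermolecular ether formation or a five-membered closure takes over, or the ring may be attacked at the brominated para carbon. The fallback keeps the C1–C10 disconnection but changes the electrophile to a primary iodide. It sets out from 13: LiI and AcOH in THF open the epoxide at C1 to the iodohydrin F1. TBSOTf and 2,6-lutidine silylate the phenol and the C2 alcohol to give F2. CsF in DMF then cleaves only the aryl silyl ether, and the caesium phenoxide closes ring A by displacement of iodide at C1 (chair, C2 silyloxy group equatorial) to the silylated bromodienone F3. Formate hydrogenolysis as in step 10 brings F3 back to the route at 17.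

Step 13. The C5 cation may be captured by fluoride from the boron reagent, a C4 methyl group may migrate, or the epoxide may survive at the temperature the silyl ethers allow, before the hydride shift takes place. The fallback sets out from 17: dihydroxylation of C5=C6 from the α face (catalytic OsO4, NMO, acetone/H2O) gives the cis-5α,6α-diol F4. A pinacol rearrangement under fluoride-free acid (catalytic TsOH, benzene, rt) ionises the tertiary C5 hydroxyl and the free C6 hydroxyl drives the same β-face hydride shift. The fallback returns to the route at 19. It avoids fluoride capture but not the methyl shift, which belongs to the same cation.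

Step 14. Hydride may arrive from the α face of C6, or with poor facial selectivity, so that the 6β-alcohol forms. The fallback sets out from 19 and sets C6 by substitution: the 6β-alcohol F5 obtained from the reduction is inverted by a Mitsunobu reaction (PPh3, DIAD, 4-nitrobenzoic acid) to the 6α-ester F6, and methanolysis (K2CO3, MeOH) returns to the route at 20.

**Further compounds**

F1 | step 9 | 4-bromo-6-{[tert-butyl(dimethyl)silyl]oxymethyl}-3-[(4S)-4-hydroxy-5-iodo-2-methylpentan-2-yl]-2-methylphenol | Cc1c(O)c(CO[Si](C)(C)C(C)(C)C)cc(Br)c1C(C)(C)C[C@H](O)CI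
F2 | step 9 | bis-silyl ether of F1 (aryl and C2 oxygen silylated) | Cc1c(O[Si](C)(C)C(C)(C)C)c(CO[Si](C)(C)C(C)(C)C)cc(Br)c1C(C)(C)C[C@H](O[Si](C)(C)C(C)(C)C)CI
F3 | step 9 | 6-bromo-2α,17-bis-silyloxy dienone (C2 silyl ether of 15) | CC1(C)C[C@H](O[Si](C)(C)C(C)(C)C)C[C@]2(C)C(=O)C(CO[Si](C)(C)C(C)(C)C)=CC(Br)=C12
F4 | step 13 | 5α,6α-dihydroxy enone from 17 | CC1(C)C[C@H](O[Si](C)(C)C(C)(C)C)C[C@]2(C)C(=O)C(CO[Si](C)(C)C(C)(C)C)=C[C@H](O)[C@@]12O
F5 | step 14 | 6β-hydroxy enone (C6 epimer of 20) | CC1(C)C[C@H](O[Si](C)(C)C(C)(C)C)C[C@]2(C)C(=O)C(CO[Si](C)(C)C(C)(C)C)=C[C@@H](O)[C@H]12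
F6 | step 14 | 6α-(4-nitrobenzoyloxy) enone | CC1(C)C[C@H](O[Si](C)(C)C(C)(C)C)C[C@]2(C)C(=O)C(CO[Si](C)(C)C(C)(C)C)=C[C@H](OC(=O)c3ccc(cc3)[N+](=O)[O-])[C@H]12
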